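**Retrosynthetic overview**

1. Target 24 is a 5-deoxy biflavanoid: an all-trans 4-arylflavan-3-ol (upper unit, rings A/B/C) bonded through C4 to C6 of ring D of a 2,3-trans-3,4-cis flavan-3,4-diol (lower unit, rings D/E/F). The last steps are methanolysis of an acetate and a cyclic carbonate and hydrogenolysis of six benzyl ethers.
2. Ring C is disconnected across C4a–C4 and C2–C3. An O-aryl oxocarbenium ion (ring A–O1=C2–ring B, released from an O-aryl O-pivaloyl acetal) and an (E)-enol acetate C3=C4 standing on C6 of the finished lower unit are joined in a chiral-anion-controlled oxa-Povarov [4+2] that sets C2, C3 and C4 at once.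
3. Enabling feature: C4 is bonded to C6 of ring D, ortho to O7 and para to O1 of that ring, so ring D makes the enol acetate a styrene that is nucleophilic at C3 and cation-stabilising at C4. Ring A is a resorcinol ether whose C4a (ortho to O1, para to O7) is ready for Friedel–Crafts closure.
4. The enol acetate comes from a C6 bromide by Suzuki–Miyaura vinylborylation and copper-catalysed acyloxylation. The lower unit comes from a 6-bromochromone by asymmetric conjugate arylation (C2), reduction and dehydration to the flav-3-ene, and dihydroxylation anti to the C2 aryl group (C3, C4).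
5. Ring order: ring F (chromone closure, step 2), then ring C (step 12); rings A, B, D and E are bought as arenes.

Key step: step 12

Assumption: the sense of induction of the pyridine-oxazoline ligand of step 3 is taken as written; should it give the opposite sense, its mirror-image form would be used. The enantiomer of the chiral acid of step 12 is chosen so that 22 is formed.

**Route**

Step 1
Reactants: 1 1-(5-bromo-2,4-dihydroxyphenyl)ethanone
Product: 2 1-[4-(benzyloxy)-5-bromo-2-hydroxyphenyl]ethanone
Conditions: BnBr (1.05 equiv), K2CO3, acetone, reflux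
Reagents that add atoms: benzyl bromide, BrCc1ccccc1
Why: Williamson etherification in which the 2-hydroxyl, hydrogen-bonded to the acetyl carbonyl, stays free, so only the 4-hydroxyl should be benzylated.

Step 2
Reactants: 2 1-[4-(benzyloxy)-5-bromo-2-hydroxyphenyl]ethanone
Product: 4 7-(benzyloxy)-6-bromo-4H-chromen-4-one, via enaminone 3 (not isolated)
Conditions: Me2NCH(OMe)2, toluene, 100 °C; then conc. HCl, CH2Cl2, 40 °C
Reagents that add atoms: N,N-dimethylformamide dimethyl acetal, COC(OC)N(C)C
Why: Enaminone condensation of the methyl ketone followed by acid-promoted cyclisation with loss of dimethylamine is the standard chromone synthesis and closes ring F.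

Step 3
Reactants: 4 7-(benzyloxy)-6-bromo-4H-chromen-4-one; 5 [3,4-bis(benzyloxy)phenyl]boronic acid
Product: 6 (2S)-7-(benzyloxy)-2-[3,4-bis(benzyloxy)phenyl]-6-bromo-2,3-dihydro-4H-chromen-4-one
Conditions: Pd(OCOCF3)2 (5 mol%), (R)-4-tert-butyl-2-(pyridin-2-yl)-4,5-dihydrooxazole (6 mol%), NH4PF6 (30 mol%), H2O (5 equiv), ClCH2CH2Cl, 60 °C
Reagents that add atoms: none
Why: Asymmetric conjugate addition of an arylboronic acid to a chromone, in which the chiral pyridine-oxazoline ligand on divalent palladium sets C2 (catalyst control) and the aryl bromide should survive because no zerovalent palladium is formed.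

Step 4
Reactants: 6 (2S)-flavanone
Product: 7 (2S,4S)-7-(benzyloxy)-2-[3,4-bis(benzyloxy)phenyl]-6-bromo-3,4-dihydro-2H-chromen-4-ol
Conditions: NaBH4, THF/MeOH, 0 °C
Reagents that add atoms: none
Why: Borohydride 1,2-reduction of the aryl ketone, expected to give mainly the 2,4-cis alcohol by axial hydride delivery; the C4 configuration is of no consequence because it is removed in step 5.

Step 5
Reactants: 7 (2S,4S)-flavan-4-ol
Product: 9 (2S)-7-(benzyloxy)-2-[3,4-bis(benzyloxy)phenyl]-6-bromo-2H-chromene, via 4-mesylate 8 (not isolated)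
Conditions: MsCl, Et3N (excess), CH2Cl2, 0 °C to rt
Reagents that add atoms: none
Why: Sulfonylation and base-induced elimination of the benzylic sulfonate, which is activated by the para benzyloxy group, should give the conjugated flav-3-ene without touching C2, and the low temperature avoids electrocyclic ring opening.

Step 6
Reactants: 9 (2S)-flav-3-ene
Product: 10 (2R,3S,4S)-7-(benzyloxy)-2-[3,4-bis(benzyloxy)phenyl]-6-bromo-3,4-dihydro-2H-chromene-3,4-diol
Conditions: K2OsO4·2H2O (2 mol%), N-methylmorpholine N-oxide, acetone/H2O, rt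
Reagents that add atoms: N-methylmorpholine N-oxide, C[N+]1([O-])CCOCC1; water, O
Why: Catalytic osmium syn-dihydroxylation, which on flav-3-enes adds to the face anti to the C2 aryl group, so C3 and C4 are set by substrate control as the 2,3-trans-3,4-cis diol.

Step 7
Reactants: 10 (2R,3S,4S)-diol
Product: 11 3,4-cyclic carbonate of diol 10 (cis-fused 1,3-dioxolan-2-one; configuration as in 10)
Conditions: 1,1'-carbonyldiimidazole, CH2Cl2, rt to 40 °C
Reagents that add atoms: 1,1'-carbonyldiimidazole, O=C(n1ccnc1)n1ccnc1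
Why: Carbonylation of a cis-1,2-diol gives the five-membered carbonate, whose electron-poor oxygen should keep the benzylic C4–O bond from ionising under the acid of step 12; no stereocentre is touched.

Step 8
Reactants: 11 bromo carbonate; 12 (E)-1,2-bis(4,4,5,5-tetramethyl-1,3,2-dioxaborolan-2-yl)ethene
Product: 13 analogue of 11 bearing an (E)-2-(4,4,5,5-tetramethyl-1,3,2-dioxaborolan-2-yl)ethenyl group at C6 in place of bromine
Conditions: 12 (3 equiv), PdCl2(dppf) (5 mol%), CsF, 1,4-dioxane, 80 °C
Reagents that add atoms: none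
Why: Suzuki–Miyaura mono-coupling of the aryl bromide with an excess of the symmetrical diborylethene should transfer one vinyl terminus with retention of the E geometry, and the anhydrous fluoride base spares the carbonate.

Step 9
Reactants: 13 (E)-alkenyl pinacol boronate
Product: 14 potassium (E)-alkenyltrifluoroborate corresponding to 13
Conditions: KHF2 (aq.), MeOH, rt
Reagents that add atoms: potassium hydrogen difluoride, [K+].[F-].F
Why: Standard exchange of a pinacol boronate into the trifluoroborate salt, the boron form required for the acyloxylation of step 10; the alkene geometry is unaffected.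

Step 10
Reactants: 14 potassium (E)-alkenyltrifluoroborate
Product: 15 (E)-2-aryl-ethenyl acetate of the lower unit (aryl = C6 of the carbonate-protected flavan)
Conditions: AcOH, CuBr (10 mol%), 4-(dimethylamino)pyridine (20 mol%), 4 Å MS, O2 (1 atm), CH2Cl2, 40 °C
Reagents that add atoms: acetic acid, CC(=O)O
Why: Chan–Lam-type copper-catalysed oxidative C–O coupling of an alkenyltrifluoroborate with a carboxylic acid, which proceeds with retention of alkene geometry and should give the (E)-enol acetate only.

Step 11
Reactants: 16 3,4-bis(benzyloxy)benzaldehyde; 17 3-(benzyloxy)phenol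
Product: 19 [3-(benzyloxy)phenoxy][3,4-bis(benzyloxy)phenyl]methyl 2,2-dimethylpropanoate (racemic), via chloro pivalate 18 (not isolated)
Conditions: t-BuCOCl, ZnCl2 (2 mol%), CH2Cl2, 0 °C to rt; then 17, NaH, THF, -20 °C
Reagents that add atoms: pivaloyl chloride, CC(C)(C)C(Cl)=O
Why: Addition of an acyl chloride to the aldehyde gives the α-chloroalkyl ester, which O-alkylates the sodium phenoxide as in the preparation of acyloxyalkyl aryl ethers; the bulky pivalate disfavours attack at the acyl carbon, and the acetal centre is lost on ionisation in step 12.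

Step 12
Reactants: 15 (E)-enol acetate; 19 O-aryl O-pivaloyl acetal
Product: 22 hexa-O-benzyl dimer with all-trans ring C carrying 3-O-acetyl and the lower 3,4-cyclic carbonate (configurations as in target 24), via aryl oxocarbenium ion 20 (not isolated), via benzylic cation 21 (not isolated)
Conditions: 19 (1.5 equiv), the appropriate enantiomer of the imidodiphosphorimidate acid (ArO2)P(=NSO2CF3)–NH–P(=NSO2CF3)(O2Ar) with ArO2 = 3,3'-bis[3,5-bis(trifluoromethyl)phenyl]-1,1'-binaphthalene-2,2'-diolate (5 mol%), toluene/CH2Cl2 4:1, -60 °C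
Reagents that add atoms: none
Why: Proposed new method: the chiral acid protonates the pivalate carbonyl of 19 and expels pivalic acid to give the E-configured O-aryl oxocarbenium ion 20 as a contact ion pair with the confined chiral anion; C3 of enol acetate 15 attacks C2 of this cationic 2-oxadiene (C4a=C8a–O1=C2) to give benzylic cation 21, which ring A captures at the carbon ortho to O1 and para to its benzyloxy group, and the proton lost on rearomatisation returns the acid. The closest known reaction type is the oxa-Povarov reaction of O-aryl oxocarbenium ions with styrenes under stoichiometric SnCl4, together with chiral Brønsted acid catalysed Povarov reactions of N-aryl iminium ions; new here are counter-anion control of an oxocarbenium [4+2] and an enol ester as the alkene. Ring C, the only ring closed, is formed as a six-membered ring in a formal inverse-electron-demand [4+2] whose second bond is an intramolecular Friedel–Crafts alkylation. The relative configuration should follow from the E geometry of both partners and an endo placement of ring D under the oxadiene, which puts the C2 aryl, C3 acetoxy and C4 aryl groups all trans (all equatorial), the acetate carbonyl shielding the cis face of C4 in 21; the absolute configuration at C2, C3 and C4 is set by the chiral anion, because the stereocentres of the lower unit lie too far from the alkene to interfere. The step needs attack through C3 and not C4, secured by the ortho (O7) and para (O1) oxygens of ring D that stabilise positive charge at C4 while acylation damps the enol oxygen; it needs closure para to the benzyloxy group of ring A, secured by lower hindrance at that carbon; and it needs the lower C4–O bond to stay intact, secured by the electron-poor cyclic carbonate.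

Step 13
Reactants: 22 protected dimer
Product: 23 hexa-O-benzyl dimer with free upper 3-OH and free lower 3-OH and 4-OH (configurations as in target 24)
Conditions: K2CO3 (cat.), MeOH/THF, rt
Reagents that add atoms: none
Why: Base-catalysed transesterification removes the acetate and the cyclic carbonate together; with every phenol still benzylated no phenoxide can expel the benzylic oxygen, so no stereocentre should be disturbed.

Step 14
Reactants: 23 hexa-O-benzyl triol
Product: 24 (2R,3S,4R)-2-(3,4-dihydroxyphenyl)-4-[(2R,3S,4S)-2-(3,4-dihydroxyphenyl)-3,4,7-trihydroxy-3,4-dihydro-2H-chromen-6-yl]-3,4-dihydro-2H-chromene-3,7-diol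
Conditions: H2 (1 atm), 10% Pd/C, THF/MeOH, rt, acid-free, filtration under argon
Reagents that add atoms: none
Why: Catalytic hydrogenolysis cleaves aryl benzyl ethers much faster than a secondary benzylic C–OH bond, the cyclic 2-aryl ether bonds or the C4–C6 bond between the units under neutral conditions, so the six phenols should be released without loss of the lower 4-hydroxyl.

**Compound list**

1 | 1-(5-bromo-2,4-dihydroxyphenyl)ethanone | CC(=O)c1cc(Br)c(O)cc1O | starting material
2 | 1-[4-(benzyloxy)-5-bromo-2-hydroxyphenyl]ethanone | CC(=O)c1cc(Br)c(OCc2ccccc2)cc1O | intermediate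
3 | (E)-1-[4-(benzyloxy)-5-bromo-2-hydroxyphenyl]-3-(dimethylamino)prop-2-en-1-one | CN(C)/C=C/C(=O)c1cc(Br)c(OCc2ccccc2)cc1O | intermediate
4 | 7-(benzyloxy)-6-bromo-4H-chromen-4-one | O=c1ccoc2cc(OCc3ccccc3)c(Br)cc12 | intermediate
5 | [3,4-bis(benzyloxy)phenyl]boronic acid | OB(O)c1ccc(OCc2ccccc2)c(OCc2ccccc2)c1 | starting material
6 | (2S)-7-(benzyloxy)-2-[3,4-bis(benzyloxy)phenyl]-6-bromo-2,3-dihydro-4H-chromen-4-one | O=C1C[C@@H](c2ccc(OCc3ccccc3)c(OCc3ccccc3)c2)Oc2cc(OCc3ccccc3)c(Br)cc21 | intermediate
7 | (2S,4S)-7-(benzyloxy)-2-[3,4-bis(benzyloxy)phenyl]-6-bromo-3,4-dihydro-2H-chromen-4-ol (2,4-cis) | O[C@H]1C[C@@H](c2ccc(OCc3ccccc3)c(OCc3ccccc3)c2)Oc2cc(OCc3ccccc3)c(Br)cc21 | intermediate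
8 | 4-methanesulfonate of 7 | CS(=O)(=O)O[C@H]1C[C@@H](c2ccc(OCc3ccccc3)c(OCc3ccccc3)c2)Oc2cc(OCc3ccccc3)c(Br)cc21 | intermediate
9 | (2S)-7-(benzyloxy)-2-[3,4-bis(benzyloxy)phenyl]-6-bromo-2H-chromene | C1=C[C@@H](c2ccc(OCc3ccccc3)c(OCc3ccccc3)c2)Oc2cc(OCc3ccccc3)c(Br)cc21 | intermediate
10 | (2R,3S,4S)-7-(benzyloxy)-2-[3,4-bis(benzyloxy)phenyl]-6-bromo-3,4-dihydro-2H-chromene-3,4-diol (2,3-trans-3,4-cis) | Brc1cc2c(cc1OCc1ccccc1)O[C@H](c1ccc(OCc3ccccc3)c(OCc3ccccc3)c1)[C@@H](O)[C@H]2O | intermediate
11 | 3,4-cyclic carbonate of 10 (configuration as in 10) | Brc1cc2c(cc1OCc1ccccc1)O[C@H](c1ccc(OCc3ccccc3)c(OCc3ccccc3)c1)[C@@H](OC(=O)O3)[C@H]23 | intermediate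
12 | (E)-1,2-bis(4,4,5,5-tetramethyl-1,3,2-dioxaborolan-2-yl)ethene | CC1(C)OB(/C=C/B2OC(C)(C)C(C)(C)O2)OC1(C)C | starting material
13 | 6-[(E)-2-(pinacolboryl)ethenyl] analogue of 11 | CC1(C)OB(/C=C/c2cc3c(cc2OCc2ccccc2)O[C@H](c2ccc(OCc4ccccc4)c(OCc4ccccc4)c2)[C@@H](OC(=O)O4)[C@H]34)OC1(C)C | intermediate
14 | potassium (E)-alkenyltrifluoroborate from 13 | [K+].F[B-](F)(F)/C=C/c1cc2c(cc1OCc1ccccc1)O[C@H](c1ccc(OCc3ccccc3)c(OCc3ccccc3)c1)[C@@H](OC(=O)O3)[C@H]23 | intermediate
15 | (E)-2-aryl-ethenyl acetate of the carbonate-protected lower unit | CC(=O)O/C=C/c1cc2c(cc1OCc1ccccc1)O[C@H](c1ccc(OCc3ccccc3)c(OCc3ccccc3)c1)[C@@H](OC(=O)O3)[C@H]23 | intermediate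
16 | 3,4-bis(benzyloxy)benzaldehyde | O=Cc1ccc(OCc2ccccc2)c(OCc2ccccc2)c1 | starting material
17 | 3-(benzyloxy)phenol | Oc1cccc(OCc2ccccc2)c1 | starting material
18 | [3,4-bis(benzyloxy)phenyl](chloro)methyl 2,2-dimethylpropanoate (racemic) | CC(C)(C)C(=O)OC(Cl)c1ccc(OCc2ccccc2)c(OCc2ccccc2)c1 | intermediate
19 | [3-(benzyloxy)phenoxy][3,4-bis(benzyloxy)phenyl]methyl 2,2-dimethylpropanoate (racemic) | CC(C)(C)C(=O)OC(Oc1cccc(OCc2ccccc2)c1)c1ccc(OCc2ccccc2)c(OCc2ccccc2)c1 | intermediate
20 | (E)-O-[3-(benzyloxy)phenyl] oxocarbenium ion of 3,4-bis(benzyloxy)benzaldehyde (paired with the catalyst anion) | c1ccccc1COc1cccc(/[O+]=C/c2ccc(OCc3ccccc3)c(OCc3ccccc3)c2)c1 | intermediate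
21 | open-chain benzylic cation after C2–C3 bond formation (C2 and C3 as in 22) | c1ccccc1COc1cccc(c1)O[C@H](c1ccc(OCc3ccccc3)c(OCc3ccccc3)c1)[C@@H](OC(C)=O)[CH+]c1cc2c(cc1OCc1ccccc1)O[C@H](c1ccc(OCc3ccccc3)c(OCc3ccccc3)c1)[C@@H](OC(=O)O3)[C@H]23 | intermediate
22 | hexa-O-benzyl dimer, upper ring all-trans with 3-O-acetyl, lower 3,4-cyclic carbonate | c1ccccc1COc1ccc2c(c1)O[C@H](c1ccc(OCc3ccccc3)c(OCc3ccccc3)c1)[C@@H](OC(C)=O)[C@@H]2c1cc2c(cc1OCc1ccccc1)O[C@H](c1ccc(OCc3ccccc3)c(OCc3ccccc3)c1)[C@@H](OC(=O)O3)[C@H]23 | intermediate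
23 | hexa-O-benzyl dimer with free upper 3-OH and lower 3,4-diol | c1ccccc1COc1ccc2c(c1)O[C@H](c1ccc(OCc3ccccc3)c(OCc3ccccc3)c1)[C@@H](O)[C@@H]2c1cc2c(cc1OCc1ccccc1)O[C@H](c1ccc(OCc3ccccc3)c(OCc3ccccc3)c1)[C@@H](O)[C@H]2O | intermediate
24 | (2R,3S,4R)-2-(3,4-dihydroxyphenyl)-4-[(2R,3S,4S)-2-(3,4-dihydroxyphenyl)-3,4,7-trihydroxy-3,4-dihydro-2H-chromen-6-yl]-3,4-dihydro-2H-chromene-3,7-diol | Oc1ccc2c(c1)O[C@H](c1ccc(O)c(O)c1)[C@@H](O)[C@@H]2c1cc2c(cc1O)O[C@H](c1ccc(O)c(O)c1)[C@@H](O)[C@H]2O | target

**Step count and risks**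

Total step count: 14. Longest linear sequence: 13 steps (steps 1 to 10, then 12, 13 and 14); step 11 is a one-step branch.

Steps most likely to fail:

1. Step 12 (Proposed new method). What may go wrong:
   - insufficient facial control by the chiral anion, so that the all-trans adduct with the mirror-image upper ring forms alongside;
   - leakage to the 2,3-cis adduct through an exo approach;
   - acid-induced oligomerisation of the enol acetate;
   - Friedel–Crafts attack of the oxocarbenium ion at C8 of ring D.

   Fallback: the classical flavan-3,4-diol condensation, which forms the bond between the units instead of ring C. It sets out from 9. Bromine–lithium exchange (n-BuLi, THF, -78 °C) and quenching with MeOH should give the bromine-free (2S)-7-(benzyloxy)-2-[3,4-bis(benzyloxy)phenyl]-2H-chromene F1. Dihydroxylation as in step 6 should give the (2R,3S,4S)-tri-O-benzyl flavan-3,4-diol F2, and part of it is converted as in step 7 into its 3,4-cyclic carbonate F3. Slow addition of F2 to an excess of F3 with BF3·OEt2 in CH2Cl2 at -40 to 0 °C ionises only the free benzylic 4-hydroxyl of F2. The cation should be taken up by C6 of F3 (para to the ring oxygen, less hindered than C8) on the face anti to the 3-hydroxyl, giving the 3,4-trans coupled dimer carbonate F4. Methanolysis as in step 13 returns the route to 23.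

2. Step 10. What may go wrong: protodeboronation or oxidative homocoupling of the alkenylboron species outrunning C–O bond formation on this large, electron-rich substrate.

   Fallback: an enolisation route that sets out from 13. Oxidation of the C–B bond with anhydrous Me3NO (THF, 60 °C) and mild aqueous work-up should give the arylacetaldehyde F5. O-Acetylation of its enol (Ac2O, Et3N, cat. 4-(dimethylamino)pyridine, CH2Cl2, rt) should give the enol acetate as an E/Z mixture. The E isomer is separated by chromatography and rejoins the route at 15; the Z isomer can be re-equilibrated with a trace of iodine.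

3. Step 14. What may go wrong: hydrogenolytic loss of the benzylic 4-hydroxyl of the lower unit, or its ionisation on an acidic catalyst surface, before all six benzyl ethers are cleaved.

   Fallback: mask the carbinols as silyl ethers during hydrogenolysis, setting out from 23. Silylation with t-BuMe2SiOTf and 2,6-lutidine (CH2Cl2, -78 to 0 °C) should give the tris(tert-butyldimethylsilyl) ether F6, whose hindered benzylic silyl ether resists hydrogenolysis. Hydrogenolysis (H2, Pd/C, EtOAc) should then give the hexaphenol tris(silyl) ether F7. Desilylation with Bu4NF buffered with AcOH (THF, 0 °C to rt), under which the phenols stay protonated, returns the route to 24.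

**Further compounds**

F1 | step 12 | (2S)-7-(benzyloxy)-2-[3,4-bis(benzyloxy)phenyl]-2H-chromene | C1=C[C@@H](c2ccc(OCc3ccccc3)c(OCc3ccccc3)c2)Oc2cc(OCc3ccccc3)ccc21
F2 | step 12 | (2R,3S,4S)-7-(benzyloxy)-2-[3,4-bis(benzyloxy)phenyl]-3,4-dihydro-2H-chromene-3,4-diol | c1cc2c(cc1OCc1ccccc1)O[C@H](c1ccc(OCc3ccccc3)c(OCc3ccccc3)c1)[C@@H](O)[C@H]2O
F3 | step 12 | 3,4-cyclic carbonate of F2 | c1cc2c(cc1OCc1ccccc1)O[C@H](c1ccc(OCc3ccccc3)c(OCc3ccccc3)c1)[C@@H](OC(=O)O3)[C@H]23
F4 | step 12 | hexa-O-benzyl dimer with free upper 3-OH and lower 3,4-cyclic carbonate | c1ccccc1COc1ccc2c(c1)O[C@H](c1ccc(OCc3ccccc3)c(OCc3ccccc3)c1)[C@@H](O)[C@@H]2c1cc2c(cc1OCc1ccccc1)O[C@H](c1ccc(OCc3ccccc3)c(OCc3ccccc3)c1)[C@@H](OC(=O)O3)[C@H]23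
F5 | step 10 | 2-aryl-acetaldehyde of the carbonate-protected lower unit | O=CCc1cc2c(cc1OCc1ccccc1)O[C@H](c1ccc(OCc3ccccc3)c(OCc3ccccc3)c1)[C@@H](OC(=O)O3)[C@H]23
F6 | step 14 | tris(tert-butyldimethylsilyl) ether of 23 | c1ccccc1COc1ccc2c(c1)O[C@H](c1ccc(OCc3ccccc3)c(OCc3ccccc3)c1)[C@@H](O[Si](C)(C)C(C)(C)C)[C@@H]2c1cc2c(cc1OCc1ccccc1)O[C@H](c1ccc(OCc3ccccc3)c(OCc3ccccc3)c1)[C@@H](O[Si](C)(C)C(C)(C)C)[C@H]2O[Si](C)(C)C(C)(C)C
F7 | step 14 | tris(tert-butyldimethylsilyl) ether of 24 at the three alcohol oxygens | Oc1ccc2c(c1)O[C@H](c1ccc(O)c(O)c1)[C@@H](O[Si](C)(C)C(C)(C)C)[C@@H]2c1cc2c(cc1O)O[C@H](c1ccc(O)c(O)c1)[C@@H](O[Si](C)(C)C(C)(C)C)[C@H]2O[Si](C)(C)C(C)(C)C
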